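## Structural features

The target is an isocoumarin: benzene ring A fused to an α-pyranone, with a pentyl chain on C3, a free hydroxyl on C6 and an aryl ether oxygen on C8. Ring B is a benzene with one hydrogen only (C3'): carboxylic acid on C1', hydroxyls on C2' and C4', the ether oxygen on C5' and a second pentyl chain on C6'. The rings are joined only through the C8–O–C5' diaryl ether; its oxygen is flanked on ring B by the C4' oxygen and the C6' pentyl group and lies on ring A next to the carbon that carries the lactone carbonyl. There is no stereocentre, so nothing of that kind has to be set or protected. The fragile parts are the 2,4-dihydroxy-6-alkylbenzoic acid (it loses carbon dioxide on heating or in strong acid), the enol-lactone (it opens in base) and the electron-rich phenols. The real difficulty is regiochemical: ring A needs a 1,2,3,5 pattern (C8a carbonyl, C4a methine, oxygens on C8 and C6), ring B needs five different substituents in a fixed order, and the hindered ether must join the right pair of carbons. The key step uses the fact that C8a and C4a are neighbours and that C8a adjoins the oxygenated C8: an aryne across C8a–C4a is polarised by the C8 oxygen, so a malonate can deliver C4 to C4a and C1 to C8a in one operation.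

## Logic of the disconnections

25 to 24. The bonds cut are the three aryl O–CH3 bonds (on O6, O2', O4') and the ester O–CH3 bond. The acid and the phenols are the fragile functions, so they are unveiled last and together. The gain is that 24 is inert to base, fluoride and organometallic reagents. The forward step must break four O–CH3 bonds without opening the lactone and without heating the liberated acid.

24 to 22, then to 20 and 21. The lactone bond O2–C1 is cut, a carboxyl group is put back on C4, and C3–C4 is cut. The enol-lactone is the enol ester of a benzyl ketone that has an ester on C8a, and that ketone is the acylation product of an arylacetate. The pyranone ring and the pentyl chain thus reduce to 20 and the six-carbon 21. The forward steps need C-acylation of the one acidic methylene of 20, loss of the auxiliary ester carbon, and closure through oxygen and not through carbon, which calls for acid.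

20 to 17 and 18, through 19. The bonds C4a–C4 and C8a–C1 are cut together. The two carbon substituents are neighbours, 18 holds both a nucleophilic carbon and a transferable ester, and 19 is polarised by the oxygen on C8. Ring A is reduced to 17, which carries only heteroatom substituents, and two skeletal bonds come from one reagent. The forward step needs addition at C4a only, and 17 must hold no acidic or fluoride-labile group, so every oxygen is methyl-capped.

17 to 16, then to 11. The O–CH3 bond on the later O6 is cut first. The C–Si and O–S bonds are then traced back to the single C–Br bond of 11 by a silyl shift from oxygen to carbon. Silicon must sit on the carbon between the ether oxygen and the triflate oxygen. A deprotonation-based silylation of a ring A phenol derivative could not be trusted to choose this carbon over the one between the two small oxygen substituents, and it would expose the ester and the benzylic CH2 of ring B to strong base. A bromine atom fixes the carbon, and only the oxygen next to it can hand over its silyl group, which also tells the two ring A oxygens apart. The forward step needs halogen–lithium exchange to be much faster than any reaction at the ester.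

11 to 10. The C–Br bond is cut. Ring A of 10 is symmetric: the two positions beside the ether oxygen are equivalent, each para to one hydroxyl and ortho to the other, while the third position is only ortho to hydroxyls. Regiochemistry then follows from the intrinsic directing effects. The forward step needs mono-bromination of a very electron-rich ring with ring B untouched.

10 to 9, then to 7 and 8. The two benzyl O–C bonds are cut, then the aryl C–O bond on the ring A side of the ether. Cutting on this side makes the hindered component the nucleophile 7 and the electrophile the symmetric, unhindered 8; the reverse polarity would need a doubly ortho-substituted aryl halide. The result is two fragments of similar size. The forward step needs a copper-catalysed coupling that accepts a phenol with two ortho substituents, and benzyl groups that leave by hydrogenolysis without touching the methyl ethers.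

7 to 6, then to 3 and 4, then to 2 and 1. The bonds cut are C5'–O, the bond from C1' to the carboxyl carbon, two C–Br bonds and two O–CH3 bonds. C1' and C5' are the two equivalent positions flanking the pentyl chain of 2; brominating both gives the symmetric 3, and one halogen–lithium exchange then tells them apart with no regiochemical question. Ring B thus comes from 1 and the one-carbon reagent 4. The forward steps need mono-exchange and hydroxylation of a hindered bromide without saponifying the ester.

## Other disconnections considered

Alternative 1: The cut runs through ring B at C1'–C2' and C5'–C6', so ring B is assembled last from an open-chain diene and an alkyne. In the forward sense the bis(silyloxy)diene A2, which carries the finished isocoumarin as an aryloxy group on its terminal carbon, would combine with methyl oct-2-ynoate A3 in a [4+2] cycloaddition. Elimination of the alkoxy group and desilylation on acidic work-up would give the resorcylate A1.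
- In its favour: the polarity of the partners places all six substituents of ring B in one step. Ring B arrives with free hydroxyls, so fewer methyl groups remain to be removed than in the chosen plan; here the alternative is better. The hindered ether oxygen never has to act as nucleophile in a metal-catalysed coupling, which is equal or better.
- Against it here: A2 has a tetrasubstituted, oxygen-bearing diene terminus and A3 is a β-alkyl ynoate of modest reactivity, so the cycloaddition would need heat that endangers the silyl enol ethers and the enol-lactone. A2 must be made by double enolisation with strong base in the presence of the lactone. The isocoumarin with its C8 oxygen must exist beforehand, so the regiochemical problem of ring A is moved and not solved.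
- Comparison: on structure it answers ring B and leaves ring A open, while the chosen plan answers ring A and builds ring B by stepwise substitution of a symmetric arene. On mechanism a thermal cycloaddition of a hindered diene is less predictable than an aryne insertion governed by one neighbouring oxygen. On step economy ring B in one step beats the four steps to 7, but the separate preparation of the ring A portion and of A2 should bring the total to about the same length.

Alternative 2: The cut runs through ring B at C1'–C6' and C2'–C3'. In the forward sense 18 would add to the β-carbon of the α-aryloxy enone A5 under an alkoxide base, the methyl ketone would close on a malonate ester to a cyclohexane-1,3-dione, and dehydrogenation in the same flask would give the resorcylate A4. The alkynyl ester of A4 would later be cyclised to the isocoumarin.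
- In its favour: the annulation is the direct counterpart of the classical enone–malonate route to 6-alkylresorcylates, it uses cheap reagents and no low-temperature organometallic chemistry (better), and it draws its carbon from 18 as the chosen plan does (equal).
- Against it here: the donor oxygen on the α-carbon of A5 lowers its acceptor strength. In the cyclohexanedione the aryloxy group sits next to a carbonyl and can leave as phenoxide, which would aromatise the ring without oxidant and without the ether. A halogenating oxidant would also attack the electron-rich ring A and the alkyne. A5 needs an aldol-type condensation at the oxygen-bearing carbon of its ketone precursor. A4 still needs a 6-endo and not a 5-exo cyclisation, and ring A with ester, alkyne and two oxygens must be made separately.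
- Comparison: on structure it solves ring B only. On mechanism the ether link is at risk in the very step that completes ring B, while in the chosen plan the ether is a spectator of the key step. On step economy no clear advantage is expected, because the ring A fragment needs its own multi-step synthesis.

Alternative 3: The cut runs through ring A at C6–C7 and C5–C4a; C7, C8, C8a, C4a and the whole pyranone come from the bis-pyrone A7. In the forward sense the electron-rich alkene A8 would add across the diene of the aryloxy-bearing pyranone ring of A7, the bicyclic adduct would lose its lactone bridge by decarboxylation and then one alkoxy group, and the benzene ring of A6 would appear. A6 is the same compound as 24.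
- In its favour: the isocoumarin arrives with lactone and C3 pentyl in place, so steps 11 and 12 would not be needed (better). The ether would be made by addition–elimination of 7 at an activated C4 of the pyranone, easier for a hindered phenol than a copper-catalysed coupling (better). Ring A regiochemistry is set by the polarity of the pyranone (equal in principle).
- Against it here: A7 holds two pyranone rings that can each act as diene, and the aryloxy donor deactivates the ring that should react, so site selectivity is uncertain. A8 is prone to conjugate addition and oligomerisation under forcing conditions. The bis-lactone can be opened at its carbonyl carbons by the phenoxide of 7 in competition with substitution.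
- Comparison: on structure both plans meet at 24. On mechanism a cycloaddition–cycloreversion cascade depending on a balance between two dienes is set against an insertion steered by a single substituent. On step economy the alternative is two steps shorter after its key step, but A7 needs its own preparation and activation, so the totals should be similar.

Key step: step 10

Assumption: compound 8 is taken to be purchasable; ring A atoms are numbered as in the isocoumarin (C1 to C8a) and ring B atoms from C1' (bearing the carboxyl) to C6' (bearing the pentyl chain).

Step 1
Reactants: 1 olivetol (5-pentylbenzene-1,3-diol)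
Product: 2 1,3-dimethoxy-5-pentylbenzene
Conditions: MeI (2.5 equiv), K2CO3 (3 equiv), acetone, reflux
Reagents that add atoms: iodomethane, CI
Why: Double Williamson O-methylation of an unhindered resorcinol; methyl ethers are chosen because they should survive every later organometallic, fluoride and acid step.

Step 2
Reactants: 2 1,3-dimethoxy-5-pentylbenzene
Product: 3 2,4-dibromo-1,5-dimethoxy-3-pentylbenzene
Conditions: NBS (2.1 equiv), MeCN, 0 °C → rt
Reagents that add atoms: N-bromosuccinimide, O=C1CCC(=O)N1Br
Why: Electrophilic aromatic bromination; each bromine should enter para to one methoxy group and beside the pentyl chain, the position between the two methoxy groups being the slowest, so the symmetric dibromide activates both future ring B sites (C1' and C5') at once.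

Step 3
Reactants: 3 2,4-dibromo-1,5-dimethoxy-3-pentylbenzene; 4 methyl chloroformate
Product: 6 methyl 5-bromo-2,4-dimethoxy-6-pentylbenzoate, via aryllithium 5 (not isolated)
Conditions: n-BuLi (1.05 equiv), THF, −78 °C; then 4 (1.5 equiv), −78 °C → rt
Reagents that add atoms: none
Why: Bromine–lithium exchange at one of two equivalent C–Br bonds (a second exchange on the aryllithium is slower) and acylation of the aryllithium by the chloroformate; this desymmetrisation puts the ester on C1' and leaves bromine on C5'.

Step 4
Reactants: 6 methyl 5-bromo-2,4-dimethoxy-6-pentylbenzoate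
Product: 7 methyl 5-hydroxy-2,4-dimethoxy-6-pentylbenzoate
Conditions: Pd2(dba)3 (2 mol %), t-BuXPhos (8 mol %), KOH (3 equiv), 1,4-dioxane–H2O, 100 °C; then aq. HCl
Reagents that add atoms: potassium hydroxide, [K+].[OH-]
Why: Palladium-catalysed hydroxylation of an aryl bromide (C–O coupling with hydroxide), a reaction type that accepts doubly ortho-substituted electron-rich bromides; the methyl ester lies between two ortho substituents and should resist saponification.

Step 5
Reactants: 7 methyl 5-hydroxy-2,4-dimethoxy-6-pentylbenzoate; 8 1-bromo-3,5-bis(benzyloxy)benzene
Product: 9 methyl 5-[3,5-bis(benzyloxy)phenoxy]-2,4-dimethoxy-6-pentylbenzoate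
Conditions: CuI (10 mol %), picolinic acid (20 mol %), K3PO4 (2 equiv), DMSO, 100 °C
Reagents that add atoms: none
Why: Ullmann-type copper-catalysed diaryl ether synthesis; the hindered partner is the phenol, which the picolinic acid system tolerates, and the aryl bromide is unhindered and symmetric, so no regiochemical question arises.

Step 6
Reactants: 9 methyl 5-[3,5-bis(benzyloxy)phenoxy]-2,4-dimethoxy-6-pentylbenzoate
Product: 10 methyl 5-(3,5-dihydroxyphenoxy)-2,4-dimethoxy-6-pentylbenzoate
Conditions: H2 (1 atm), Pd/C (10 %), EtOAc–MeOH, rt
Reagents that add atoms: none
Why: Hydrogenolysis of both benzyl ethers; methyl ethers, ester and diaryl ether are inert, and the product is a symmetric resorcinol.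

Step 7
Reactants: 10 methyl 5-(3,5-dihydroxyphenoxy)-2,4-dimethoxy-6-pentylbenzoate
Product: 11 methyl 5-(2-bromo-3,5-dihydroxyphenoxy)-2,4-dimethoxy-6-pentylbenzoate
Conditions: NBS (1.0 equiv), THF–CH2Cl2, −78 °C
Reagents that add atoms: N-bromosuccinimide, O=C1CCC(=O)N1Br
Why: Electrophilic aromatic bromination of the far more electron-rich ring A; the two equivalent positions beside the ether oxygen are each para to one hydroxyl and ortho to the other, the third position has only ortho activation, so bromine should enter next to the ether oxygen, while ring B is deactivated by its ester.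

Step 8
Reactants: 11 methyl 5-(2-bromo-3,5-dihydroxyphenoxy)-2,4-dimethoxy-6-pentylbenzoate
Product: 16 methyl 5-[5-hydroxy-3-(trifluoromethylsulfonyloxy)-2-(trimethylsilyl)phenoxy]-2,4-dimethoxy-6-pentylbenzoate, via bis(silyl ether) 12 (not isolated), via aryllithium 13 (not isolated), via lithium phenoxide 14 (not isolated), via silyl ether triflate 15 (not isolated)
Conditions: HN(SiMe3)2, THF, 70 °C, concentrate; n-BuLi (1.1 equiv), THF, −100 °C; Tf2O (1.2 equiv), −100 °C → rt; aq. citric acid, MeOH, 0 °C
Reagents that add atoms: hexamethyldisilazane, C[Si](C)(C)N[Si](C)(C)C; trifluoromethanesulfonic anhydride, O=S(=O)(OS(=O)(=O)C(F)(F)F)C(F)(F)F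
Why: O-silylation, bromine–lithium exchange, anionic 1,3-silyl migration from oxygen to carbon (retro-Brook rearrangement) and O-triflation of the phenoxide so formed; only the oxygen next to the lithiated carbon can give up its silyl group, so silicon ends on the carbon beside the ether oxygen and the triflate on the neighbouring oxygen, while the remote silyl ether is hydrolysed at work-up; exchange at −100 °C should outrun attack on the doubly ortho-substituted ester.

Step 9
Reactants: 16 methyl 5-[5-hydroxy-3-(trifluoromethylsulfonyloxy)-2-(trimethylsilyl)phenoxy]-2,4-dimethoxy-6-pentylbenzoate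
Product: 17 methyl 2,4-dimethoxy-5-[5-methoxy-3-(trifluoromethylsulfonyloxy)-2-(trimethylsilyl)phenoxy]-6-pentylbenzoate
Conditions: MeI (3 equiv), K2CO3 (1.5 equiv), acetone, rt
Reagents that add atoms: iodomethane, CI
Why: Williamson O-methylation of the one free phenol; without fluoride or crown ether the silyl triflate should stay intact, and the methyl cap removes the last acidic group before the aryne step.

Step 10
Reactants: 17 methyl 2,4-dimethoxy-5-[5-methoxy-3-(trifluoromethylsulfonyloxy)-2-(trimethylsilyl)phenoxy]-6-pentylbenzoate; 18 dimethyl malonate
Product: 20 methyl 5-[5-methoxy-2-(methoxycarbonyl)-3-(2-methoxy-2-oxoethyl)phenoxy]-2,4-dimethoxy-6-pentylbenzoate, via aryne 19 (not isolated)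
Conditions: CsF (3 equiv), 18 (3 equiv), MeCN, 60 °C
Reagents that add atoms: none
Why: Fluoride attacks silicon of 17 and triflate leaves from the neighbouring carbon, giving aryne 19 with its triple bond between the future C8a and C4a. The cesium enolate of 18, formed with fluoride as base, adds to C4a, the aryne carbon remote from the aryloxy group, because the aryl anion then develops at C8a beside the inductively withdrawing C8 oxygen and the aryne is distorted so that C4a is its more electrophilic end. The C8a anion attacks the adjacent ester carbonyl of the newly attached malonate (4-exo-trig) to give a benzocyclobutene alkoxide, which fragments at the former malonate C–C bond so that the ester stays on C8a and an ester-stabilised benzylic carbanion remains on C4; proton transfer from a further molecule of 18 gives 20 and carries the chain. The closest known reaction type is the fluoride-induced insertion of arynes into the C–C σ bond of malonates and β-keto esters (acyl-alkylation), in which 3-alkoxyarynes place the carbon nucleophile meta to oxygen. No ring is closed in the product (the four-membered ring is transient) and no stereocentre is formed. The step needs regioselectivity, which the C8 aryloxy group secures; the methoxy group on C6 is para to C8a and its weak inductive effect pulls, if at all, slightly the other way, but it is remote and should be overridden. It also needs acyl transfer to outrun protonation of the aryl anion and a single arylation, which a dry aprotic medium and an excess of 18 (more acidic than 20) should secure. All groups of ring B are methyl-capped and inert to fluoride, so they are spectators.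

Step 11
Reactants: 20 methyl 5-[5-methoxy-2-(methoxycarbonyl)-3-(2-methoxy-2-oxoethyl)phenoxy]-2,4-dimethoxy-6-pentylbenzoate; 21 hexanoyl chloride
Product: 22 methyl 5-[5-methoxy-2-(methoxycarbonyl)-3-(1-methoxy-1,3-dioxooctan-2-yl)phenoxy]-2,4-dimethoxy-6-pentylbenzoate (racemic)
Conditions: LiN(SiMe3)2 (2.2 equiv), THF, −78 °C; then 21 (1.1 equiv), −78 → 0 °C; aq. NH4Cl
Reagents that add atoms: none
Why: C-acylation of the lithium enolate of the arylacetate (Claisen-type acylation with an acid chloride); only the benzylic methylene is acidic enough, the second equivalent of base takes up the more acidic β-keto ester, and the new centre is racemic, enolisable and lost in the next step.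

Step 12
Reactants: 22 methyl 5-[5-methoxy-2-(methoxycarbonyl)-3-(1-methoxy-1,3-dioxooctan-2-yl)phenoxy]-2,4-dimethoxy-6-pentylbenzoate
Product: 24 methyl 2,4-dimethoxy-5-[(6-methoxy-1-oxo-3-pentyl-1H-isochromen-8-yl)oxy]-6-pentylbenzoate, via keto ester 23 (not isolated)
Conditions: AcOH–6 M aq. HCl (3:1), 100 °C
Reagents that add atoms: none
Why: Acid hydrolysis of the unhindered β-keto ester and decarboxylation of the β-keto acid, then acid-catalysed enol lactonisation onto the neighbouring aryl ester (6-exo-trig acyl substitution by the enol oxygen); acid is used because base would favour carbon attack of the other enolate on the ester and lead to a naphthalenediol, and the doubly ortho-substituted ester of ring B and the aryl methyl ethers should survive.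

Step 13
Reactants: 24 methyl 2,4-dimethoxy-5-[(6-methoxy-1-oxo-3-pentyl-1H-isochromen-8-yl)oxy]-6-pentylbenzoate
Product: 25 2,4-dihydroxy-5-[(6-hydroxy-1-oxo-3-pentyl-1H-isochromen-8-yl)oxy]-6-pentylbenzoic acid
Conditions: BBr3 (12 equiv), CH2Cl2, −78 °C → rt; then H2O, 0 °C
Reagents that add atoms: none
Why: Lewis acid cleavage of three aryl methyl ethers and O-alkyl cleavage of the methyl ester by bromide on the boron-bound substrate; the ester is attacked at its methyl group, so the shielding of its carbonyl does not matter, and work-up is kept cold because the liberated acid decarboxylates when heated in acid.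

Compound list

1 | olivetol (5-pentylbenzene-1,3-diol) | CCCCCc1cc(O)cc(O)c1 | starting material
2 | 1,3-dimethoxy-5-pentylbenzene | CCCCCc1cc(OC)cc(OC)c1 | intermediate
3 | 2,4-dibromo-1,5-dimethoxy-3-pentylbenzene | CCCCCc1c(Br)c(OC)cc(OC)c1Br | intermediate
4 | methyl chloroformate | COC(=O)Cl | starting material
5 | (3-bromo-4,6-dimethoxy-2-pentylphenyl)lithium | [Li]c1c(OC)cc(OC)c(Br)c1CCCCC | intermediate (not isolated)
6 | methyl 5-bromo-2,4-dimethoxy-6-pentylbenzoate | COC(=O)c1c(OC)cc(OC)c(Br)c1CCCCC | intermediate
7 | methyl 5-hydroxy-2,4-dimethoxy-6-pentylbenzoate | COC(=O)c1c(OC)cc(OC)c(O)c1CCCCC | intermediate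
8 | 1-bromo-3,5-bis(benzyloxy)benzene | Brc1cc(OCc2ccccc2)cc(OCc2ccccc2)c1 | starting material
9 | methyl 5-[3,5-bis(benzyloxy)phenoxy]-2,4-dimethoxy-6-pentylbenzoate | COC(=O)c1c(OC)cc(OC)c(Oc2cc(OCc3ccccc3)cc(OCc3ccccc3)c2)c1CCCCC | intermediate
10 | methyl 5-(3,5-dihydroxyphenoxy)-2,4-dimethoxy-6-pentylbenzoate | COC(=O)c1c(OC)cc(OC)c(Oc2cc(O)cc(O)c2)c1CCCCC | intermediate
11 | methyl 5-(2-bromo-3,5-dihydroxyphenoxy)-2,4-dimethoxy-6-pentylbenzoate | COC(=O)c1c(OC)cc(OC)c(Oc2cc(O)cc(O)c2Br)c1CCCCC | intermediate
12 | methyl 5-[2-bromo-3,5-bis(trimethylsilyloxy)phenoxy]-2,4-dimethoxy-6-pentylbenzoate | COC(=O)c1c(OC)cc(OC)c(Oc2cc(O[Si](C)(C)C)cc(O[Si](C)(C)C)c2Br)c1CCCCC | intermediate (not isolated)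
13 | methyl 5-[2-lithio-3,5-bis(trimethylsilyloxy)phenoxy]-2,4-dimethoxy-6-pentylbenzoate | COC(=O)c1c(OC)cc(OC)c(Oc2cc(O[Si](C)(C)C)cc(O[Si](C)(C)C)c2[Li])c1CCCCC | intermediate (not isolated)
14 | lithium 3-[4,6-dimethoxy-3-(methoxycarbonyl)-2-pentylphenoxy]-2-(trimethylsilyl)-5-(trimethylsilyloxy)phenoxide | COC(=O)c1c(OC)cc(OC)c(Oc2cc(O[Si](C)(C)C)cc([O-])c2[Si](C)(C)C)c1CCCCC.[Li+] | intermediate (not isolated)
15 | methyl 2,4-dimethoxy-6-pentyl-5-[3-(trifluoromethylsulfonyloxy)-2-(trimethylsilyl)-5-(trimethylsilyloxy)phenoxy]benzoate | COC(=O)c1c(OC)cc(OC)c(Oc2cc(O[Si](C)(C)C)cc(OS(=O)(=O)C(F)(F)F)c2[Si](C)(C)C)c1CCCCC | intermediate (not isolated)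
16 | methyl 5-[5-hydroxy-3-(trifluoromethylsulfonyloxy)-2-(trimethylsilyl)phenoxy]-2,4-dimethoxy-6-pentylbenzoate | COC(=O)c1c(OC)cc(OC)c(Oc2cc(O)cc(OS(=O)(=O)C(F)(F)F)c2[Si](C)(C)C)c1CCCCC | intermediate
17 | methyl 2,4-dimethoxy-5-[5-methoxy-3-(trifluoromethylsulfonyloxy)-2-(trimethylsilyl)phenoxy]-6-pentylbenzoate | COc1cc(OS(=O)(=O)C(F)(F)F)c([Si](C)(C)C)c(Oc2c(OC)cc(OC)c(C(=O)OC)c2CCCCC)c1 | intermediate
18 | dimethyl malonate | COC(=O)CC(=O)OC | starting material
19 | methyl 5-(2,3-didehydro-5-methoxyphenoxy)-2,4-dimethoxy-6-pentylbenzoate (the 3-aryloxy-5-methoxybenzyne) | COC1=CC#CC(Oc2c(OC)cc(OC)c(C(=O)OC)c2CCCCC)=C1 | intermediate (not isolated)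
20 | methyl 5-[5-methoxy-2-(methoxycarbonyl)-3-(2-methoxy-2-oxoethyl)phenoxy]-2,4-dimethoxy-6-pentylbenzoate | COC(=O)Cc1cc(OC)cc(Oc2c(OC)cc(OC)c(C(=O)OC)c2CCCCC)c1C(=O)OC | intermediate
21 | hexanoyl chloride | CCCCCC(Cl)=O | starting material
22 | methyl 5-[5-methoxy-2-(methoxycarbonyl)-3-(1-methoxy-1,3-dioxooctan-2-yl)phenoxy]-2,4-dimethoxy-6-pentylbenzoate (racemic) | CCCCCC(=O)C(C(=O)OC)c1cc(OC)cc(Oc2c(OC)cc(OC)c(C(=O)OC)c2CCCCC)c1C(=O)OC | intermediate
23 | methyl 5-[5-methoxy-2-(methoxycarbonyl)-3-(2-oxoheptyl)phenoxy]-2,4-dimethoxy-6-pentylbenzoate | CCCCCC(=O)Cc1cc(OC)cc(Oc2c(OC)cc(OC)c(C(=O)OC)c2CCCCC)c1C(=O)OC | intermediate (not isolated)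
24 | methyl 2,4-dimethoxy-5-[(6-methoxy-1-oxo-3-pentyl-1H-isochromen-8-yl)oxy]-6-pentylbenzoate | CCCCCc1cc2cc(OC)cc(Oc3c(OC)cc(OC)c(C(=O)OC)c3CCCCC)c2c(=O)o1 | intermediate
25 | 2,4-dihydroxy-5-[(6-hydroxy-1-oxo-3-pentyl-1H-isochromen-8-yl)oxy]-6-pentylbenzoic acid | CCCCCc1cc2cc(O)cc(Oc3c(O)cc(O)c(C(=O)O)c3CCCCC)c2c(=O)o1 | target

Total step count: 13. Longest linear sequence: 13 steps, from 1 to 25; compounds 4, 8, 18 and 21 enter as purchased reagents.

Steps least certain to work

Step 10 (key step). What may go wrong: protonation of the C8a aryl anion before the ester has migrated, which gives plain arylation of the malonate; a second arylation of the product; capture of the aryne by a methoxy oxygen of ring B from within the molecule; or erosion of regioselectivity by the C6 methoxy group. The aryl anion is very basic and the acyl shift passes through a strained four-membered ring, which is why these can compete. Fallback, setting out from 17 and avoiding an aryne: ipso-iododesilylation with ICl (CH2Cl2, −78 °C) should give methyl 5-[2-iodo-5-methoxy-3-(trifluoromethylsulfonyloxy)phenoxy]-2,4-dimethoxy-6-pentylbenzoate F1. Palladium-catalysed methoxycarbonylation of the C–I bond (Pd(OAc)2, Xantphos, CO, MeOH, Et3N, 70 °C), which reacts well before the triflate, should give methyl 5-[5-methoxy-2-(methoxycarbonyl)-3-(trifluoromethylsulfonyloxy)phenoxy]-2,4-dimethoxy-6-pentylbenzoate F2. Cross-coupling of the triflate with the Reformatsky reagent BrZnCH2CO2Me (Pd2(dba)3, XPhos, THF, 60 °C) comes back to the route at 20. The positions of silicon and triflate in 17 then fix the regiochemistry.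

Step 8. What may go wrong: loss of chemoselectivity of the alkyllithium (addition to the ring B ester, deprotonation at its benzylic CH2, or cleavage of an O–Si bond instead of exchange), and loss of silicon from carbon during the acidic hydrolysis of the remaining silyl ether. Fallback, setting out from 11 and using no alkyllithium: after O-silylation to 12, palladium-catalysed silylation of the C–Br bond with hexamethyldisilane (Pd2(dba)3, 2-(di-tert-butylphosphino)biphenyl, LiOAc, DMF, 100 °C) and aqueous work-up should give methyl 5-[3,5-dihydroxy-2-(trimethylsilyl)phenoxy]-2,4-dimethoxy-6-pentylbenzoate F3. The hydroxyl beside the trimethylsilyl group is shielded, so MeI (1 equiv) with K2CO3 in acetone should methylate the remote hydroxyl to methyl 5-[3-hydroxy-5-methoxy-2-(trimethylsilyl)phenoxy]-2,4-dimethoxy-6-pentylbenzoate F4. O-Triflation (Tf2O, pyridine, CH2Cl2, 0 °C) comes back to the route at 17.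

Step 7. What may go wrong: loss of site control between the position beside the ether oxygen and the one between the hydroxyls, and over-bromination or oxidation of a very electron-rich ring. Fallback, setting out from 9: bromination of the less activated dibenzyl ether (NBS, MeCN, 0 °C), where the position between the two benzyloxy groups is more shielded, should give methyl 5-[3,5-bis(benzyloxy)-2-bromophenoxy]-2,4-dimethoxy-6-pentylbenzoate F5. Debenzylation with BCl3 and pentamethylbenzene (CH2Cl2, −78 °C), which spares the C–Br bond, comes back to the route at 11.

Step 4. What may go wrong: saponification of the ester by hot hydroxide, or reduction of the C–Br bond instead of hydroxylation. Fallback, setting out from 3 with a changed order of events: mono-exchange (n-BuLi, THF, −78 °C), B(OMe)3, then H2O2 with aq. NaOH should give 3-bromo-4,6-dimethoxy-2-pentylphenol F6. Its dianion (n-BuLi, 2.2 equiv, −78 → −20 °C) with CO2 should give 3-hydroxy-4,6-dimethoxy-2-pentylbenzoic acid F7. Selective esterification of the carboxylate (MeI, KHCO3, DMF) comes back to the route at 7.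

Step 12. What may go wrong: slow hydrolysis of the β-keto ester so that the reaction stalls at an isocoumarin-4-carboxylate, and, on prolonged heating, hydrolysis followed by decarboxylation at the ring B ester. Fallback, setting out from 22: Krapcho dealkoxycarbonylation (LiCl, DMSO–H2O, 130 °C) removes the activated ester under neutral conditions and lets 23 be isolated; TsOH·H2O in toluene at 100 °C then closes the lactone and comes back to the route at 24. This fallback makes no compound outside the list (F0).

Step 13. What may go wrong: incomplete cleavage of the hindered methyl ester, or decarboxylation of the product acid during acidic work-up. Fallback, setting out from 24: nucleophilic O-alkyl cleavage of the ester alone (LiI, pyridine, reflux) should give 2,4-dimethoxy-5-[(6-methoxy-1-oxo-3-pentyl-1H-isochromen-8-yl)oxy]-6-pentylbenzoic acid F8. BBr3 (CH2Cl2, −78 → 0 °C) then has only the three aryl ethers to cleave and comes back to the route at 25.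

Further compounds

F1 | step 10 | methyl 5-[2-iodo-5-methoxy-3-(trifluoromethylsulfonyloxy)phenoxy]-2,4-dimethoxy-6-pentylbenzoate | COc1cc(OS(=O)(=O)C(F)(F)F)c(I)c(Oc2c(OC)cc(OC)c(C(=O)OC)c2CCCCC)c1
F2 | step 10 | methyl 5-[5-methoxy-2-(methoxycarbonyl)-3-(trifluoromethylsulfonyloxy)phenoxy]-2,4-dimethoxy-6-pentylbenzoate | COc1cc(OS(=O)(=O)C(F)(F)F)c(C(=O)OC)c(Oc2c(OC)cc(OC)c(C(=O)OC)c2CCCCC)c1
F3 | step 8 | methyl 5-[3,5-dihydroxy-2-(trimethylsilyl)phenoxy]-2,4-dimethoxy-6-pentylbenzoate | COC(=O)c1c(OC)cc(OC)c(Oc2cc(O)cc(O)c2[Si](C)(C)C)c1CCCCC
F4 | step 8 | methyl 5-[3-hydroxy-5-methoxy-2-(trimethylsilyl)phenoxy]-2,4-dimethoxy-6-pentylbenzoate | COc1cc(O)c([Si](C)(C)C)c(Oc2c(OC)cc(OC)c(C(=O)OC)c2CCCCC)c1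
F5 | step 7 | methyl 5-[3,5-bis(benzyloxy)-2-bromophenoxy]-2,4-dimethoxy-6-pentylbenzoate | COC(=O)c1c(OC)cc(OC)c(Oc2cc(OCc3ccccc3)cc(OCc3ccccc3)c2Br)c1CCCCC
F6 | step 4 | 3-bromo-4,6-dimethoxy-2-pentylphenol | CCCCCc1c(O)c(OC)cc(OC)c1Br
F7 | step 4 | 3-hydroxy-4,6-dimethoxy-2-pentylbenzoic acid | CCCCCc1c(O)c(OC)cc(OC)c1C(=O)O
F0 | step 12 | none | none
F8 | step 13 | 2,4-dimethoxy-5-[(6-methoxy-1-oxo-3-pentyl-1H-isochromen-8-yl)oxy]-6-pentylbenzoic acid | CCCCCc1cc2cc(OC)cc(Oc3c(OC)cc(OC)c(C(=O)O)c3CCCCC)c2c(=O)o1
A1 | alternative 1 | methyl 2,4-dihydroxy-5-[(6-methoxy-1-oxo-3-pentylisochromen-8-yl)oxy]-6-pentylbenzoate | CCCCCc1cc2cc(OC)cc(Oc3c(O)cc(O)c(C(=O)OC)c3CCCCC)c2c(=O)o1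
A2 | alternative 1 | 1-methoxy-4-[(6-methoxy-1-oxo-3-pentylisochromen-8-yl)oxy]-1,3-bis(trimethylsilyloxy)buta-1,3-diene (double-bond geometry not defined) | COC(O[Si](C)(C)C)=CC(O[Si](C)(C)C)=COc1cc(OC)cc2cc(CCCCC)oc(=O)c12
A3 | alternative 1 | methyl oct-2-ynoate | CCCCCC#CC(=O)OC
A4 | alternative 2 | methyl 5-[3-(hept-1-ynyl)-5-methoxy-2-(methoxycarbonyl)phenoxy]-2,4-dihydroxy-6-pentylbenzoate | CCCCCC#Cc1cc(OC)cc(Oc2c(O)cc(O)c(C(=O)OC)c2CCCCC)c1C(=O)OC
A5 | alternative 2 | methyl 2-(hept-1-ynyl)-4-methoxy-6-[(2-oxonon-3-en-3-yl)oxy]benzoate (double-bond geometry not defined) | CCCCCC=C(Oc1cc(OC)cc(C#CCCCCC)c1C(=O)OC)C(C)=O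
A6 | alternative 3 | methyl 2,4-dimethoxy-5-[(6-methoxy-1-oxo-3-pentylisochromen-8-yl)oxy]-6-pentylbenzoate | CCCCCc1cc2cc(OC)cc(Oc3c(OC)cc(OC)c(C(=O)OC)c3CCCCC)c2c(=O)o1
A7 | alternative 3 | methyl 5-[(2,5-dioxo-7-pentyl-2H,5H-pyrano[4,3-b]pyran-4-yl)oxy]-2,4-dimethoxy-6-pentylbenzoate | CCCCCc1cc2oc(=O)cc(Oc3c(OC)cc(OC)c(C(=O)OC)c3CCCCC)c2c(=O)o1
A8 | alternative 3 | 1,1-dimethoxyethene | C=C(OC)OC
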